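Compound numbers are those of the steps and the compound list; 18 is the target.

## Analysis of the target

- Target 18 is 2,4-dihydroxy-5-methyl-6-(13-methyltetradecyl)benzoic acid: one benzene ring carrying CO2H (C1), OH (C2), H (C3), OH (C4), CH3 (C5) and the chain (CH2)12CH(CH3)2 (C6).
- There is no stereocentre and no stereogenic double bond, so the problem is purely constitutional: five substituents in the right order around one ring.
- The feature the route is built on is the chain carboxyl–C1–C2–C3–C4–C5–C6–C1′. It carries oxygen, or a former carbonyl, on every second carbon (carboxyl carbon, C2, C4, C6), and the methyl sits on a methylene-derived carbon (C5). The ring is a folded, C-methylated tetraketide with an iso-C16 acyl starter.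
- In that chain the ring bond C1–C6 is the one bond that joins a doubly activated nucleophilic carbon (C1, between carboxyl and C2 carbonyl) to an electrophilic ketone carbon (C6).
- The β-resorcylic acid is sensitive: ipso-protonation at C1 (ortho/para to two OH groups) leads to decarboxylation under acid or heat.
- The carboxyl is flanked by OH and the long chain, so its simple esters resist saponification.
- The resorcinol ring is electron-rich and open to electrophiles and oxidants at C3.
- The C15 chain makes every intermediate waxy and non-polar, so regioisomers cannot be expected to separate; the substitution pattern has to be right by construction.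

## Retrosynthetic reasoning

**Benzyl C–O bond (18 from 17).** The acid is freed last from benzyl ester 17 by hydrogenolysis. This is neutral and runs at room temperature, so neither the hindered acyl carbon nor the decarboxylation-prone acid meets acid, base or heat. The saturated chain and the arene are inert to it.

**Ring bond C1–C6 (17 from 16, 15, 14 and 12 + 13).** The arene is opened at C1–C6, the bond a polyketide synthase would form. This gives the open-chain benzyl 3,5,7-triketo ester 15 by way of the cyclic aldol 16. It is cut here because it is the only ring bond whose formation is programmed by the oxygen pattern itself: chain C2 is the most acidic carbon, the C7 ketone lies six atoms away, and the product is aromatic. All five ring substituents are then fixed by the sequence of the chain and not by selectivity on an arene. Ester 15 is not stored: it comes from acylketene 14, set free by retro-[4+2] loss of acetone from diketo-dioxinone 12 and captured by benzyl alcohol 13. The forward step has to unmask, esterify, cyclise and dehydrate in one operation.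

**Chain bond between CH(CH3) and the long-chain C=O (12 from 11 + 6).** Diketo-dioxinone 12 is cut between C3′ and C4′ of its side chain (ring C5–C6 of the target). This separates the whole lipophilic C16 acyl unit, as Weinreb amide 6, from a small triketide equivalent, dianion 11 of keto-dioxinone 10. The C-methyl group is already in 10 as part of an ethyl ketone, so no separate C-methylation among three acidic sites is needed.

**Dioxinone side-chain bond (10 from 9 + 8).** Keto-dioxinone 10 is cut between C1′ and C2′ into lithium dienolate 9, made from commercial dioxinone 7, and propanoyl chloride 8. The forward reaction is a γ-selective C-acylation.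

**Amide and chain bonds (6 from 5 and 4; 4 from 3 + 2).** Weinreb amide 6 comes from acid 4 via acyl imidazole 5. The iso-branched acid 4 is cut between chain carbons C11′ and C12′ (target numbering) into 12-bromododecanoic acid 1, coupled as its carboxylate 3, and isobutylmagnesium bromide 2. Both are cheap, and the iso terminus is placed by one sp3–sp3 coupling without touching the carboxyl.

## Alternatives that were turned down

**Alternative 1: functionalisation of a preformed arene (the textbook route).**
- Disconnection: the C1–carboxyl bond and the benzylic end of the chain, with the benzene ring bought.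
- Forward: olefination and hydrogenation on a dimethoxytoluene core give 1,5-dimethoxy-2-methyl-3-(13-methyltetradecyl)benzene A1. The key step is Vilsmeier formylation of A1 at the position between chain and methoxy to give aldehyde A2. Pinnick oxidation gives acid A3, and double O-demethylation gives 18.
- Turned down because:
  - no commercial arene carries methyl, chain and two meta oxygens in this order, so the core of A1 itself costs several steps;
  - the formylation must choose between the site flanked by two methoxy groups and the site buttressed by chain and methyl, and isomers of such waxy compounds would not separate;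
  - the last step has to cleave two aryl methyl ethers with a strong Lewis acid on a β-resorcylic acid, the conditions under which C1 is protonated and CO2 is lost;
  - the count is eight or more steps, none of which builds complexity.

**Alternative 2: [4+2] cycloaddition of a 1,3-bis(silyloxy)diene with an ynoate.**
- Disconnection: ring bonds C1–C2 and C5–C6.
- Forward: methyl 16-methylheptadec-2-ynoate A4 and 1-methoxy-1,3-bis(trimethylsilyloxy)penta-1,3-diene A5 combine, lose methanol and silyl groups, and give methyl ester A6 with the correct pattern.
- Turned down because:
  - the new C5–C6 bond joins the methyl-bearing diene terminus to the β-carbon of a β-alkyl ynoate, a poor dienophile that needs temperatures at which such dienes suffer silyl migration and decomposition;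
  - A4 needs three to four steps by itself;
  - the product is a di-ortho-substituted methyl benzoate that resists hydrolysis, while the acid does not survive forcing conditions.

**Alternative 3: Michael–Claisen annulation and oxidative aromatisation.**
- Disconnection: ring bonds C1–C6 (Michael) and C3–C4 (Claisen).
- Forward: ethyl (E)-2,16-dimethylheptadec-2-enoate A7 and ethyl acetoacetate A8 give dihydroresorcylate A9, which is dehydrogenated to ethyl ester A10.
- Turned down because:
  - A7 is an α-methyl-β-alkyl enoate, a hindered and deactivated Michael acceptor, so the addition is slow and reversible;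
  - the ring is built one oxidation level too low, and the dehydrogenation of such diones (halogenation–elimination or quinone oxidants) tends to functionalise the free position C3;
  - the route again ends in a hindered alkyl ester.

Key step: step 5

Remark on the chemistry: the SMILES contains no stereogenic element, so 18 is achiral; "single enantiomer" is read as the single constitution given, and no step needs stereocontrol.

## Route

Step 1
Reactants: 1 12-bromododecanoic acid; 2 isobutylmagnesium bromide
Product: 4 14-methylpentadecanoic acid, via bromomagnesium 12-bromododecanoate 3 (not isolated)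
Conditions: 2 (1.0 equiv), THF, −20 °C; then Li2CuCl4 (3 mol %), 2 (1.5–2 equiv), −20 °C → rt; 1 M HCl
Reagents that add atoms: none
Why: Kochi-type copper-catalysed sp3–sp3 coupling of a primary alkyl bromide with a primary Grignard reagent; the first equivalent of 2 turns the acid into carboxylate 3, which is inert to the Grignard reagent at this temperature, so only the C–Br bond reacts.

Step 2
Reactants: 4 14-methylpentadecanoic acid
Product: 6 N-methoxy-N,14-dimethylpentadecanamide, via acyl imidazole 5 (not isolated)
Conditions: CDI (1.2 equiv), CH2Cl2, rt; then MeNH(OMe)·HCl (1.5 equiv), rt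
Reagents that add atoms: N,O-dimethylhydroxylamine hydrochloride, CNOC.Cl
Why: Standard Weinreb amide formation by carbonyldiimidazole activation and aminolysis of acyl imidazole 5; nothing else in the molecule can react.

Step 3
Reactants: 7 2,2,6-trimethyl-4H-1,3-dioxin-4-one; 8 propanoyl chloride
Product: 10 2,2-dimethyl-6-(2-oxobutyl)-4H-1,3-dioxin-4-one, via lithium dienolate 9 (not isolated)
Conditions: 7 (2.1 equiv), LiHMDS (2.2 equiv), THF, −78 °C; then 8 (1.0 equiv), −78 °C; 1 M HCl
Reagents that add atoms: none
Why: Claisen-type γ-C-acylation of the dioxinone dienolate by an acid chloride; two equivalents of 9 are used because product 10 is more acidic than 7 and is at once deprotonated, which also shields it from a second acylation.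

Step 4
Reactants: 10 2,2-dimethyl-6-(2-oxobutyl)-4H-1,3-dioxin-4-one; 6 N-methoxy-N,14-dimethylpentadecanamide
Product: 12 6-(3,17-dimethyl-2,4-dioxooctadecyl)-2,2-dimethyl-4H-1,3-dioxin-4-one, via dilithium dianion 11 (not isolated)
Conditions: 10 (1.5 equiv), LDA (3.2 equiv), THF, −78 °C; then 6 (1.0 equiv), −78 → −20 °C; 1 M HCl to pH 3; crude 12 used directly
Reagents that add atoms: none
Why: Crossed Claisen condensation of a 1,3-dianion with a Weinreb amide: the dianion reacts at its last-formed, most basic carbon C3′, and the chelated tetrahedral adduct persists until the quench, which prevents over-addition and proton exchange; the new C3′ centre is racemic, labile and erased in step 5.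

Step 5
Reactants: 12 6-(3,17-dimethyl-2,4-dioxooctadecyl)-2,2-dimethyl-4H-1,3-dioxin-4-one; 13 benzyl alcohol
Product: 17 benzyl 2,4-dihydroxy-5-methyl-6-(13-methyltetradecyl)benzoate, via acylketene 14 (not isolated), via benzyl triketo ester 15 (not isolated), via cyclic aldol 16 (not isolated)
Conditions: 13 (2–3 equiv), PhMe, 110 °C; then Cs2CO3 (2 equiv), CH2Cl2/i-PrOH, rt; then aq. HCl to pH 2, rt
Reagents that add atoms: none
Why: Heating 12 causes a retro-hetero-Diels–Alder loss of acetone to acylketene 14, which benzyl alcohol 13 captures at the ketene carbon to give the open tetraketide 15, the benzyl ester of the presumed biosynthetic intermediate. With Cs2CO3 the most acidic carbon of 15, C2 between the ester and the C3 ketone, adds to the C7 ketone in an intramolecular aldol reaction (6-(enolendo)-exo-trig, favoured) to give carbinol 16; acid then eliminates water and the two remaining ring ketones enolise, so that aromaticity makes the sequence irreversible. The closest known reaction type is the late-stage aromatisation of diketo-dioxinones and of 3,5,7-triketo esters to β-resorcylates. The step forms the ring bond C1–C6 and with it the whole pentasubstituted benzene, each substituent sitting where the chain of 15 placed it, so no regiochemistry on an arene has to be controlled. The selectivity needed is C2→C7 aldol over the C6→C1 Claisen mode and over O-cyclisation to pyranones: the C6 methyl group makes the Claisen product a non-aromatisable, reversibly formed 2,2-disubstituted trione, the excess of the primary alcohol outruns intramolecular capture of 14 by the diketone enol, and base is applied before acid so that the aldol closes before a 4-pyranone can form. The three stereocentres of 16 and the methine centre of 12, 14 and 15 are transient and are erased on aromatisation, so none needs control.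

Step 6
Reactants: 17 benzyl 2,4-dihydroxy-5-methyl-6-(13-methyltetradecyl)benzoate
Product: 18 2,4-dihydroxy-5-methyl-6-(13-methyltetradecyl)benzoic acid
Conditions: H2 (1 atm), 10% Pd/C, EtOAc, rt; filtration and concentration below 30 °C
Reagents that add atoms: none
Why: Hydrogenolysis of a benzyl ester frees the hindered, decarboxylation-prone acid under neutral conditions at room temperature; the arene, the phenols and the saturated chain are inert.

## Compound list

1 | 12-bromododecanoic acid | OC(=O)CCCCCCCCCCCBr | starting material
2 | isobutylmagnesium bromide | CC(C)C[Mg]Br | starting material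
3 | bromomagnesium 12-bromododecanoate | [Mg+2].[Br-].[O-]C(=O)CCCCCCCCCCCBr | intermediate (not isolated)
4 | 14-methylpentadecanoic acid | CC(C)CCCCCCCCCCCCC(=O)O | intermediate
5 | 1-(1H-imidazol-1-yl)-14-methylpentadecan-1-one (acyl imidazole) | CC(C)CCCCCCCCCCCCC(=O)n1ccnc1 | intermediate (not isolated)
6 | N-methoxy-N,14-dimethylpentadecanamide | CC(C)CCCCCCCCCCCCC(=O)N(C)OC | intermediate
7 | 2,2,6-trimethyl-4H-1,3-dioxin-4-one | CC1=CC(=O)OC(C)(C)O1 | starting material
8 | propanoyl chloride | CCC(Cl)=O | starting material
9 | lithium 2,2-dimethyl-6-methylidene-6H-1,3-dioxin-4-olate (lithium dienolate of 7) | [Li+].C=C1C=C([O-])OC(C)(C)O1 | intermediate (not isolated)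
10 | 2,2-dimethyl-6-(2-oxobutyl)-4H-1,3-dioxin-4-one | CCC(=O)CC1=CC(=O)OC(C)(C)O1 | intermediate
11 | dilithium dianion of 10 (C1′ enolate, C3′ carbanion) | [Li+].[Li+].C[CH-]C([O-])=CC1=CC(=O)OC(C)(C)O1 | intermediate (not isolated)
12 | 6-(3,17-dimethyl-2,4-dioxooctadecyl)-2,2-dimethyl-4H-1,3-dioxin-4-one (racemic at C3′, keto/enol mixture) | CC(C)CCCCCCCCCCCCC(=O)C(C)C(=O)CC1=CC(=O)OC(C)(C)O1 | intermediate
13 | benzyl alcohol | OCc1ccccc1 | starting material
14 | 6,20-dimethyl-3,5,7-trioxohenicos-1-en-1-one (acylketene) | CC(C)CCCCCCCCCCCCC(=O)C(C)C(=O)CC(=O)C=C=O | intermediate (not isolated)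
15 | benzyl 6,20-dimethyl-3,5,7-trioxohenicosanoate | CC(C)CCCCCCCCCCCCC(=O)C(C)C(=O)CC(=O)CC(=O)OCc1ccccc1 | intermediate (not isolated)
16 | benzyl 2-hydroxy-3-methyl-2-(13-methyltetradecyl)-4,6-dioxocyclohexane-1-carboxylate (mixture of diastereomers and tautomers) | CC(C)CCCCCCCCCCCCC1(O)C(C)C(=O)CC(=O)C1C(=O)OCc2ccccc2 | intermediate (not isolated)
17 | benzyl 2,4-dihydroxy-5-methyl-6-(13-methyltetradecyl)benzoate | Cc1c(O)cc(O)c(C(=O)OCc2ccccc2)c1CCCCCCCCCCCCC(C)C | intermediate
18 | 2,4-dihydroxy-5-methyl-6-(13-methyltetradecyl)benzoic acid | Cc1c(O)cc(O)c(C(=O)O)c1CCCCCCCCCCCCC(C)C | target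

## Step count and least certain steps

Total: 6 steps. Longest linear sequence: 5 steps (1, 2, 4, 5, 6); step 3 is a one-step branch that enters at step 4.

**Step 5 (key step).**
- What may go wrong: intramolecular capture of the acylketene by the enolised diketone, leading to a 4-hydroxy-2-pyranone, could compete with capture by benzyl alcohol. Retro-Claisen cleavage of the 2-methyl-1,3-diketone by alkoxide before the aldol closes, and acid-side cyclodehydration of the 3,5,7-trione to a 4-pyranone if acid arrives too early, are the other risks.
- Fallback, from 12 back to the route at 18: the ketene is never generated. Triethylamine in CH2Cl2 at rt deprotonates C1′ of 12, and the vinylogous enolate attacks the C4′ ketone through dioxinone C5. Dehydration gives 7-hydroxy-2,2,6-trimethyl-5-(13-methyltetradecyl)-4H-1,3-benzodioxin-4-one F1, in which the dioxinone ring serves as the carboxyl protecting group. F1 is opened with aqueous KOH in DMSO at 60–80 °C under argon, where the trianion does not decarboxylate. Cold acidification to pH 3 gives 18 directly, without step 6.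

**Step 4.**
- What may go wrong: incomplete second deprotonation or sluggish acylation at the secondary carbanion C3′, so that 10 and 6 are returned. Base-induced N–O cleavage of the Weinreb amide and premature cyclisation or decomposition of 12 on work-up are further risks.
- Fallback, from 6 and 10 back to the route at 12: 6 is reduced with LiAlH4 (THF, 0 °C) to 14-methylpentadecanal F2. The aldehyde is a far better electrophile for dianion 11 (THF, −78 °C) and gives 6-(4-hydroxy-3,17-dimethyl-2-oxooctadecyl)-2,2-dimethyl-4H-1,3-dioxin-4-one F3 as a mixture of diastereomers, which does not matter. Oxidation of F3 with Dess–Martin periodinane (CH2Cl2, rt) gives 12.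

**Step 3.**
- What may go wrong: O-acylation of the dienolate, acylation at the α-carbon (ring C5) in place of the γ-carbon, and double acylation of the more acidic product.
- Fallback, from 7 back to the route at 10: dienolate 9 (LiHMDS, THF, −78 °C) is added to propanal (CCC=O) in a γ-selective aldol reaction, which has no O-acylation or over-reaction channel. This gives 6-(2-hydroxybutyl)-2,2-dimethyl-4H-1,3-dioxin-4-one F4 (racemic), and Dess–Martin oxidation (CH2Cl2, rt) gives 10.

**Step 1.**
- What may go wrong: slow coupling because the magnesium carboxylate is poorly soluble, and reduction or elimination of the alkyl bromide and homocoupling, which would give fatty acids that are hard to separate from 4.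
- Fallback, from 1 back to the route at 4: 1 is heated with triphenylphosphine (MeCN, reflux) to give (11-carboxyundecyl)triphenylphosphonium bromide F5. Its ylide-carboxylate (NaHMDS, 2.1 equiv, THF) undergoes a Wittig reaction with 2-methylpropanal (CC(C)C=O) to give (Z)-14-methylpentadec-12-enoic acid F6; the double-bond geometry is irrelevant. Hydrogenation (H2, Pd/C, EtOAc) gives 4. Acid 4 is also an article of commerce, at higher cost.

## Further compounds

F1 | step 5 | 7-hydroxy-2,2,6-trimethyl-5-(13-methyltetradecyl)-4H-1,3-benzodioxin-4-one | CC1(C)OC(=O)c2c(O1)cc(O)c(C)c2CCCCCCCCCCCCC(C)C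
F2 | step 4 | 14-methylpentadecanal | CC(C)CCCCCCCCCCCCC=O
F3 | step 4 | 6-(4-hydroxy-3,17-dimethyl-2-oxooctadecyl)-2,2-dimethyl-4H-1,3-dioxin-4-one (mixture of diastereomers) | CC(C)CCCCCCCCCCCCC(O)C(C)C(=O)CC1=CC(=O)OC(C)(C)O1
F4 | step 3 | 6-(2-hydroxybutyl)-2,2-dimethyl-4H-1,3-dioxin-4-one (racemic) | CCC(O)CC1=CC(=O)OC(C)(C)O1
F5 | step 1 | (11-carboxyundecyl)triphenylphosphonium bromide | OC(=O)CCCCCCCCCCC[P+](c1ccccc1)(c1ccccc1)c1ccccc1.[Br-]
F6 | step 1 | (Z)-14-methylpentadec-12-enoic acid | CC(C)/C=C\CCCCCCCCCCC(=O)O
A1 | alternative 1 | 1,5-dimethoxy-2-methyl-3-(13-methyltetradecyl)benzene | COc1cc(OC)c(C)c(CCCCCCCCCCCCC(C)C)c1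
A2 | alternative 1 | 2,4-dimethoxy-5-methyl-6-(13-methyltetradecyl)benzaldehyde | COc1cc(OC)c(C=O)c(CCCCCCCCCCCCC(C)C)c1C
A3 | alternative 1 | 2,4-dimethoxy-5-methyl-6-(13-methyltetradecyl)benzoic acid | COc1cc(OC)c(C(=O)O)c(CCCCCCCCCCCCC(C)C)c1C
A4 | alternative 2 | methyl 16-methylheptadec-2-ynoate | CC(C)CCCCCCCCCCCCC#CC(=O)OC
A5 | alternative 2 | 1-methoxy-1,3-bis(trimethylsilyloxy)penta-1,3-diene | COC(O[Si](C)(C)C)=CC(O[Si](C)(C)C)=CC
A6 | alternative 2 | methyl 2,4-dihydroxy-5-methyl-6-(13-methyltetradecyl)benzoate | COC(=O)c1c(O)cc(O)c(C)c1CCCCCCCCCCCCC(C)C
A7 | alternative 3 | ethyl (E)-2,16-dimethylheptadec-2-enoate | CCOC(=O)/C(C)=C/CCCCCCCCCCCCC(C)C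
A8 | alternative 3 | ethyl acetoacetate | CCOC(=O)CC(C)=O
A9 | alternative 3 | ethyl 3-methyl-2-(13-methyltetradecyl)-4,6-dioxocyclohexane-1-carboxylate (mixture of diastereomers) | CCOC(=O)C1C(=O)CC(=O)C(C)C1CCCCCCCCCCCCC(C)C
A10 | alternative 3 | ethyl 2,4-dihydroxy-5-methyl-6-(13-methyltetradecyl)benzoate | CCOC(=O)c1c(O)cc(O)c(C)c1CCCCCCCCCCCCC(C)C
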